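**Assumption:** the target has no stereocentre (it is achiral), so no enantiocontrol is needed; the only stereo-element on the route is the Z-alkene of 5, and racemic or transient intermediates are marked as such.

**Retrosynthetic overview**
1. The C2–Br and C3–Br bonds come last, by double electrophilic bromination (NBS) of 4,7-dibromoindole; the two benzo bromines are carried from the start.
2. 4,7-Dibromoindole comes from ethyl 4,7-dibromoindole-2-carboxylate by saponification and decarboxylation.
3. The pyrrole ring (N1–C7a bond) is closed by Hemetsberger–Knittel nitrene C–H insertion of an α-azidocinnamate; only one ortho position is free, which fixes the 4,7-pattern.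
4. The key C–C bond (indole C2–C3) is made by intermolecular aldol condensation of 2,5-dibromobenzaldehyde with ethyl azidoacetate.
5. Ring order: the benzene ring is bought, and the pyrrole ring is the only ring formed.

**Route**

Step 1
Reactants: 1 ethyl bromoacetate
Product: 2 ethyl azidoacetate
Conditions: NaN3 (1.2 equiv), acetone/H2O 3:1, rt, 16 h; kept as a solution, never distilled to dryness
Reagents that add atoms: sodium azide, [Na+].[N-]=[N+]=[N-]
Why: Azide displaces bromide from an activated α-halo ester in a clean SN2 substitution.

Step 2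
Reactants: 3 2,5-dibromobenzaldehyde; 2 ethyl azidoacetate (4 equiv)
Product: 5 ethyl (Z)-2-azido-3-(2,5-dibromophenyl)acrylate, via aldol adduct 4 (not isolated)
Conditions: NaOEt (4 equiv), EtOH, −15 → 0 °C, 5 h
Reagents that add atoms: none
Why: The azidoacetate enolate adds to the non-enolisable aldehyde and the adduct dehydrates by E1cB to the conjugated, thermodynamically preferred Z-azidocinnamate (Knoevenagel-type aldol condensation, first stage of the Hemetsberger–Knittel synthesis), with the low temperature keeping the azide intact.

Step 3
Reactants: 5 ethyl (Z)-2-azido-3-(2,5-dibromophenyl)acrylate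
Product: 7 ethyl 4,7-dibromo-1H-indole-2-carboxylate, via 2H-azirine 6 (not isolated)
Conditions: xylenes, 140 °C, slow addition of 5 to the hot solvent, 2 h
Reagents that add atoms: none
Why: In the Hemetsberger–Knittel indolisation, thermal loss of N2 gives the azirine/vinyl nitrene, which inserts into the only free ortho C–H (the other ortho carbon carries Br) and so fixes the 4,7-dibromo pattern.

Step 4
Reactants: 7 ethyl 4,7-dibromo-1H-indole-2-carboxylate
Product: 9 4,7-dibromo-1H-indole-2-carboxylic acid, via sodium carboxylate 8 (not isolated)
Conditions: NaOH (3 equiv), EtOH/H2O 3:1, 70 °C, 3 h; then 2 M HCl to pH 2, filter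
Reagents that add atoms: sodium hydroxide, [Na+].[OH-]
Why: This is an ordinary ester saponification (BAc2) to which the indole and the aryl bromides are inert, and acidification precipitates the acid.

Step 5
Reactants: 9 4,7-dibromo-1H-indole-2-carboxylic acid
Product: 10 4,7-dibromo-1H-indole
Conditions: Cu powder (0.2 equiv), quinoline, 215 °C, N2, 1.5 h
Reagents that add atoms: none
Why: Copper-mediated protodecarboxylation of an indole-2-carboxylic acid in quinoline is the classical removal of the Hemetsberger carboxyl group, and aryl bromides survive the short heating with substoichiometric copper.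

Step 6
Reactants: 10 4,7-dibromo-1H-indole
Product: 12 2,3,4,7-tetrabromo-1H-indole, via 3,4,7-tribromoindole 11 (not isolated)
Conditions: NBS (2.1 equiv, recrystallised), dry DMF, 0 °C → rt, dark, N2; aq. Na2S2O3/NaHCO3 work-up
Reagents that add atoms: N-bromosuccinimide, O=C1CCC(=O)N1Br
Why: In this electrophilic aromatic bromination the first NBS equivalent takes the most nucleophilic C3 and the second the remaining pyrrole position C2, while the benzo ring, deactivated by two bromines, is left alone.

**Compound list**
1 | ethyl bromoacetate | CCOC(=O)CBr | starting material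
2 | ethyl azidoacetate | CCOC(=O)CN=[N+]=[N-] | intermediate
3 | 2,5-dibromobenzaldehyde | O=Cc1cc(Br)ccc1Br | starting material
4 | ethyl 2-azido-3-(2,5-dibromophenyl)-3-hydroxypropanoate (aldol adduct; racemic mixture of diastereomers, not isolated) | CCOC(=O)C(N=[N+]=[N-])C(O)c1cc(Br)ccc1Br | intermediate
5 | ethyl (Z)-2-azido-3-(2,5-dibromophenyl)acrylate | CCOC(=O)/C(N=[N+]=[N-])=C/c1cc(Br)ccc1Br | intermediate
6 | ethyl 2-(2,5-dibromophenyl)-2H-azirine-3-carboxylate (racemic, not isolated) | CCOC(=O)C1=NC1c1cc(Br)ccc1Br | intermediate
7 | ethyl 4,7-dibromo-1H-indole-2-carboxylate | CCOC(=O)c1cc2c(Br)ccc(Br)c2[nH]1 | intermediate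
8 | sodium 4,7-dibromo-1H-indole-2-carboxylate (not isolated) | [Na+].[O-]C(=O)c1cc2c(Br)ccc(Br)c2[nH]1 | intermediate
9 | 4,7-dibromo-1H-indole-2-carboxylic acid | OC(=O)c1cc2c(Br)ccc(Br)c2[nH]1 | intermediate
10 | 4,7-dibromo-1H-indole | Brc1ccc(Br)c2[nH]ccc12 | intermediate
11 | 3,4,7-tribromo-1H-indole (not isolated) | Brc1c[nH]c2c(Br)ccc(Br)c12 | intermediate
12 | 2,3,4,7-tetrabromo-1H-indole | Brc1[nH]c2c(Br)ccc(Br)c2c1Br | target

**Total step count:** 6
**Longest linear sequence:** 6 steps (1 → 2 → 5 → 7 → 9 → 10 → 12)

**Steps most likely to fail, with fallbacks**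

Step 2 (aldol condensation). The azidoacetate enolate can decompose faster than it condenses, or the reaction can stall. The fallback introduces the azide after the C–C bond is made. It sets out from 3: a Knoevenagel–Doebner condensation with ethyl hydrogen malonate (pyridine, cat. piperidine, 100 °C, decarboxylative) gives ethyl (E)-3-(2,5-dibromophenyl)acrylate F1. Br2 in CH2Cl2 adds anti to give racemic erythro ethyl 2,3-dibromo-3-(2,5-dibromophenyl)propanoate F2. NaN3 (3 equiv) in DMF at rt then displaces the α-bromide to give ethyl 2-azido-3-bromo-3-(2,5-dibromophenyl)propanoate F3, which loses HBr in the same pot. The fallback comes back to the route at 5.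

Step 5 (Cu/quinoline decarboxylation). Ullmann-type coupling or debromination at 215 °C are the risks. The fallback removes the carboxyl group by ipso-bromination instead of protonation. It sets out from 9: NBS (1.05 equiv) in DMF at 0 °C brominates C3 to give 3,4,7-tribromo-1H-indole-2-carboxylic acid F4. A second equivalent of NBS with cat. LiOAc in DMF at rt then effects bromodecarboxylation at C2 (attack at C3, 1,2-bromine shift, loss of CO2). The fallback comes back to the route at 12 and bypasses 10 altogether.

Step 6 (2,3-dibromination of the free NH indole). The second bromination may be sluggish, or the product may oxidise to an oxindole. The fallback installs the C2 bromine by directed metalation. It sets out from 10, which is brominated with only 1.0 equiv NBS (DMF, 0 °C) and the resulting 11 is isolated. NaH/PhSO2Cl in THF gives 3,4,7-tribromo-1-(phenylsulfonyl)-1H-indole F5. LDA (1.1 equiv, THF, −78 °C) deprotonates C2 without touching the C–Br bonds, and quenching with 1,2-dibromotetrachloroethane gives 2,3,4,7-tetrabromo-1-(phenylsulfonyl)-1H-indole F6. Cs2CO3 in THF/MeOH at rt removes the sulfonyl group, and the fallback comes back to the route at 12.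

**Further compounds**
F1 | step 2 | ethyl (E)-3-(2,5-dibromophenyl)acrylate | CCOC(=O)/C=C/c1cc(Br)ccc1Br
F2 | step 2 | ethyl (2R*,3S*)-2,3-dibromo-3-(2,5-dibromophenyl)propanoate (racemic, one enantiomer drawn) | CCOC(=O)[C@@H](Br)[C@@H](Br)c1cc(Br)ccc1Br
F3 | step 2 | ethyl 2-azido-3-bromo-3-(2,5-dibromophenyl)propanoate (racemic, not isolated) | CCOC(=O)C(N=[N+]=[N-])C(Br)c1cc(Br)ccc1Br
F4 | step 5 | 3,4,7-tribromo-1H-indole-2-carboxylic acid | OC(=O)c1[nH]c2c(Br)ccc(Br)c2c1Br
F5 | step 6 | 3,4,7-tribromo-1-(phenylsulfonyl)-1H-indole | O=S(=O)(c1ccccc1)n1cc(Br)c2c(Br)ccc(Br)c21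
F6 | step 6 | 2,3,4,7-tetrabromo-1-(phenylsulfonyl)-1H-indole | O=S(=O)(c1ccccc1)n1c(Br)c(Br)c2c(Br)ccc(Br)c21
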